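**Retrosynthetic overview**

1. Ring numbering: C1 (CH–O-angelate), C2 (CH2), C3/C4 (oxirane, C3 carries CH3), C5 (CH–OAc), C6 (CH–i-Pr), C7, C8 (CH2), C9/C10 (oxirane, C9 carries CH3), C10 bonded to C1. The strategy rests on C1 and C5: both are CH–O carbons allylic to, and attached at the CH end (C10, C4) of, the two (E)-trisubstituted alkenes C9=C10 and C3=C4 from which the oxiranes arise, so the target is the ten-membered hydrocarbon plus four oxygen atoms and two acyl groups.
2. Target 12 ⇐ 11 ⇐ 8: the acetate on the hindered C5–OH and the angelate on C1–OH are removed. 8 ⇐ 7: both oxiranes come from the (E,E)-diene diol by hydroxyl-assisted peracid epoxidation on the exposed faces.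
3. 7 ⇐ 5: the C1–O and C5–O bonds are made by two cytochrome P450 allylic C–H hydroxylations (retention) of the (E,E)-diene hydrocarbon; no ring is formed.
4. 5 ⇐ 4 ⇐ 3 ⇐ 1: isopropyl from isopropenyl (diimide); the ten-membered carbocycle and the C6 stereocentre from farnesyl diphosphate with (+)-germacrene A synthase; the diphosphate from (2E,6E)-farnesol.
5. Ring order: the ten-membered carbocycle first (step 3), then both oxiranes in one operation (step 6).

Key step: step 5

Remark: locants in all names follow the ring numbering of the overview, and the target is read from its SMILES as the (1R,3S,4S,5R,6S,9S,10S) isomer, whose C6 configuration is that of (+)-(R)-germacrene A.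

**Route**

Step 1
Reactants: 1 (2E,6E)-farnesol
Product: 2 (2E,6E)-farnesyl chloride
Conditions: NCS, Me2S, CH2Cl2, −40 to 0 °C
Reagents that add atoms: N-chlorosuccinimide, O=C1CCC(=O)N1Cl
Why: Corey–Kim chlorination, in which the alkoxysulfonium salt is displaced by chloride in an SN2 step at the primary allylic carbon without allylic transposition, so both (E)-alkenes are kept and no stereocentre is formed.

Step 2
Reactants: 2 (2E,6E)-farnesyl chloride
Product: 3 (2E,6E)-farnesyl diphosphate, trisammonium salt
Conditions: (n-Bu4N)3HP2O7, MeCN, rt; then Dowex 50WX8 (NH4+ form), aq NH4HCO3/i-PrOH; lyophilise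
Reagents that add atoms: tris(tetrabutylammonium) hydrogen diphosphate, CCCC[N+](CCCC)(CCCC)CCCC.CCCC[N+](CCCC)(CCCC)CCCC.CCCC[N+](CCCC)(CCCC)CCCC.OP(=O)([O-])OP(=O)([O-])[O-]; ammonium hydrogencarbonate, [NH4+].OC(=O)[O-]
Why: Davisson–Poulter diphosphorylation, an SN2 displacement of the primary allylic chloride by the diphosphate anion followed by cation exchange to the enzyme-compatible ammonium salt; no stereocentre is formed.

Step 3
Reactants: 3 (2E,6E)-farnesyl diphosphate, trisammonium salt
Product: 4 (+)-(R)-germacrene A [(3E,6R,9E)-3,9-dimethyl-6-(prop-1-en-2-yl)cyclodeca-3,9-diene]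
Conditions: (+)-germacrene A synthase (Cichorium intybus, recombinant from E. coli), MgCl2, HEPES buffer pH 7.5, dithiothreitol, pentane overlay, 30 °C
Reagents that add atoms: none
Why: Mg2+-dependent terpene synthase cyclisation: the enzyme ionises the diphosphate, the distal alkene attacks the allyl cation to close the ten-membered ring at the C5–C6 bond and a methyl proton is lost to give the isopropenyl group; the C6 stereocentre (R) is fixed by the fold of the chain in the active site and both (E)-alkenes come unchanged from 3.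

Step 4
Reactants: 4 (+)-(R)-germacrene A
Product: 5 (R)-dihydrogermacrene A [(3E,6R,9E)-3,9-dimethyl-6-(propan-2-yl)cyclodeca-3,9-diene]
Conditions: 2-O2NC6H4SO2NHNH2, Et3N, CH2Cl2, 0 °C to rt
Reagents that add atoms: none
Why: Diimide reduction (concerted syn transfer of H2 from cis-HN=NH made in the flask at room temperature): the 1,1-disubstituted isopropenyl alkene reacts far faster than the two trisubstituted ring alkenes, no acid or heat is involved (no Cope rearrangement, no transannular cyclisation), and C6 is untouched.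

Step 5
Reactants: 5 (R)-dihydrogermacrene A
Product: 7 (1R,3E,5R,6S,9E)-3,9-dimethyl-6-(propan-2-yl)cyclodeca-3,9-diene-1,5-diol, via 5-hydroxy diene 6 (not isolated)
Conditions: E. coli resting cells co-expressing two engineered CYP102A1 (P450 BM3) variants and glucose dehydrogenase, D-glucose, NADP+ (cat.), O2 (air), potassium phosphate buffer pH 7.5, 2-hydroxypropyl-β-cyclodextrin, 25 °C
Reagents that add atoms: dioxygen, O=O
Why: Proposed new method: in each P450 the oxoiron porphyrin radical cation (iron formally tetravalent) abstracts one allylic hydrogen and the iron-bound hydroxyl rebounds onto the same face of the allyl radical before it can transpose, so C–H is replaced by C–OH with retention; the first variant takes the pro-R hydrogen on C5 of 5 (giving 6) and the second the pro-R hydrogen on C1 of 6, while glucose dehydrogenase recycles NADPH. The closest known reactions are allylic hydroxylations of germacrene-type acids by plant CYP71 enzymes and of terpene hydrocarbons by engineered CYP102A1 variants; hydroxylation of this hydrocarbon at these two carbons has not been shown. No ring is closed; two C–O bonds and the stereocentres C1 (R) and C5 (R) are formed, each fixed by which of the two diastereotopic hydrogens the binding pocket holds over the oxo group, the pocket reading the C6 isopropyl stereocentre and the crossed fold of the (E,E)-diene. The step needs site selectivity for C1 and C5 over C2, C8 and the two methyl groups, and C–H abstraction in preference to epoxidation of the electron-rich alkenes; this must be found by screening and directed evolution, and the substrate helps in that the two hydrogens to be removed point to the outside of the ring and overlap with the neighbouring π bond in one and the same conformer of 5. Neutral buffer at 25 °C keeps the acid- and heat-sensitive 1,5-diene intact, and the more polar diol leaves the hydrophobic pocket, which should limit further oxidation.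

Step 6
Reactants: 7 (1R,3E,5R,6S,9E)-3,9-dimethyl-6-(propan-2-yl)cyclodeca-3,9-diene-1,5-diol
Product: 8 (1R,3S,4S,5R,6S,9S,10S)-3,4:9,10-diepoxy-3,9-dimethyl-6-(propan-2-yl)cyclodecane-1,5-diol
Conditions: m-CPBA (2.3 equiv), NaHCO3, CH2Cl2/H2O, 0 °C
Reagents that add atoms: 3-chloroperoxybenzoic acid, OOC(=O)c1cccc(Cl)c1
Why: Prilezhaev epoxidation with Henbest-type hydroxyl assistance: in the rotamer free of 1,3-allylic strain each carbinol hydrogen (H1, H5) eclipses its alkene and points at the cis methyl group, the ring carbon (C2 or C6) lies on the inner face and the hydroxyl on the exposed face at an O–C–C=C angle near 120–140°, so the hydrogen-bonded peracid adds to that exposed face and should give the threo epoxy alcohols (3S,4S and 9S,10S); the bicarbonate buffer guards against acid-induced transannular opening, and VO(acac)2/t-BuOOH is avoided because its small preferred O–C–C=C angle fits the other rotamer.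

Step 7
Reactants: 8 (1R,3S,4S,5R,6S,9S,10S)-3,4:9,10-diepoxy-3,9-dimethyl-6-(propan-2-yl)cyclodecane-1,5-diol; 9 angelic acid [(Z)-2-methylbut-2-enoic acid]
Product: 11 (1R,3S,4S,5R,6S,9S,10S)-3,4:9,10-diepoxy-5-hydroxy-3,9-dimethyl-6-(propan-2-yl)cyclodecan-1-yl (Z)-2-methylbut-2-enoate, via angelic 2,4,6-trichlorobenzoic anhydride 10 (not isolated)
Conditions: 9, 2,4,6-Cl3C6H2COCl, Et3N, toluene, rt, then filter; add 8 and Et3N, toluene, 75 °C
Reagents that add atoms: 2,4,6-trichlorobenzoyl chloride, O=C(Cl)c1c(Cl)cc(Cl)cc1Cl (its acyl group is held by 10 only)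
Why: Yamaguchi-type mixed-anhydride esterification run thermally without a nucleophilic catalyst: the alcohol attacks the angeloyl carbonyl of 10 (the other carbonyl is shielded by two ortho chlorines), the (Z)-geometry is kept because no pyridine-type catalyst can add to the β-carbon, and C1–OH (between a CH2 and an oxirane CH) should react before C5–OH (between an oxirane CH and the isopropyl-bearing C6); no stereocentre changes.

Step 8
Reactants: 11 (1R,3S,4S,5R,6S,9S,10S)-3,4:9,10-diepoxy-5-hydroxy-3,9-dimethyl-6-(propan-2-yl)cyclodecan-1-yl (Z)-2-methylbut-2-enoate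
Product: 12 (1R,3S,4S,5R,6S,9S,10S)-5-acetoxy-3,4:9,10-diepoxy-3,9-dimethyl-6-(propan-2-yl)cyclodecan-1-yl (Z)-2-methylbut-2-enoate (CNP0311463.1)
Conditions: Ac2O, DMAP (cat.), pyridine, 0 °C to rt
Reagents that add atoms: acetic anhydride, CC(=O)OC(C)=O
Why: DMAP-catalysed acetylation (acetylpyridinium transfer) of the remaining hindered secondary alcohol at C5; the angelate already in place and the oxiranes should be inert under these mild basic conditions, and no stereocentre changes.

**Compound list**

1 | (2E,6E)-farnesol | CC(C)=CCC/C(C)=C/CC/C(C)=C/CO | starting material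
2 | (2E,6E)-farnesyl chloride | CC(C)=CCC/C(C)=C/CC/C(C)=C/CCl | intermediate
3 | (2E,6E)-farnesyl diphosphate, trisammonium salt | CC(C)=CCC/C(C)=C/CC/C(C)=C/COP(=O)([O-])OP(=O)([O-])[O-].[NH4+].[NH4+].[NH4+] | intermediate
4 | (+)-(R)-germacrene A, (3E,6R,9E)-3,9-dimethyl-6-(prop-1-en-2-yl)cyclodeca-3,9-diene | C1/C(C)=C/CC/C(C)=C/C[C@H](C(C)=C)C1 | intermediate
5 | (R)-dihydrogermacrene A, (3E,6R,9E)-3,9-dimethyl-6-(propan-2-yl)cyclodeca-3,9-diene | C1/C(C)=C/CC/C(C)=C/C[C@H](C(C)C)C1 | intermediate
6 | (3E,5R,6S,9E)-3,9-dimethyl-6-(propan-2-yl)cyclodeca-3,9-dien-5-ol (formed in the flask) | C1/C(C)=C/CC/C(C)=C/[C@H](O)[C@H](C(C)C)C1 | intermediate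
7 | (1R,3E,5R,6S,9E)-3,9-dimethyl-6-(propan-2-yl)cyclodeca-3,9-diene-1,5-diol | C1/C(C)=C/[C@H](O)C/C(C)=C/[C@H](O)[C@H](C(C)C)C1 | intermediate
8 | (1R,3S,4S,5R,6S,9S,10S)-3,4:9,10-diepoxy-3,9-dimethyl-6-(propan-2-yl)cyclodecane-1,5-diol | O[C@@H]1C[C@]2(C)O[C@H]2[C@H](O)[C@H](C(C)C)CC[C@]2(C)O[C@@H]12 | intermediate
9 | angelic acid, (Z)-2-methylbut-2-enoic acid | C/C=C(/C)C(=O)O | starting material
10 | angelic 2,4,6-trichlorobenzoic anhydride (formed in the flask) | C/C=C(/C)C(=O)OC(=O)c1c(Cl)cc(Cl)cc1Cl | intermediate
11 | (1R,3S,4S,5R,6S,9S,10S)-3,4:9,10-diepoxy-5-hydroxy-3,9-dimethyl-6-(propan-2-yl)cyclodecan-1-yl (Z)-2-methylbut-2-enoate | C/C=C(/C)C(=O)O[C@@H]1C[C@]2(C)O[C@H]2[C@H](O)[C@H](C(C)C)CC[C@]2(C)O[C@@H]12 | intermediate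
12 | (1R,3S,4S,5R,6S,9S,10S)-5-acetoxy-3,4:9,10-diepoxy-3,9-dimethyl-6-(propan-2-yl)cyclodecan-1-yl (Z)-2-methylbut-2-enoate | C/C=C(/C)C(=O)O[C@@H]1C[C@]2(C)O[C@H]2[C@H](OC(C)=O)[C@H](C(C)C)CC[C@]2(C)O[C@@H]12 | target

Total step count: 8. Longest linear sequence: 8 steps (1 to 12).

**Steps most likely to fail**

Step 5 (Proposed new method). What may go wrong: no enzyme variant may deliver hydroxylation at C1 and C5 on the required face, with oxidation at C2, C8 or the methyl groups, or epoxidation of the alkenes, taking over. Fallback with known reactions only: no known reaction oxidises C1 and C5 of 5, so this fallback cannot set out from an intermediate. It leaves the route at its start, replacing farnesol 1 as starting material by commercial but-2-ynal, and comes back at diol 7.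
- A catalytic asymmetric vinylogous Mukaiyama aldol addition (SiCl4, chiral bisphosphoramide, i-Pr2NEt, CH2Cl2, −78 °C; catalyst enantiomer chosen for the 5R alcohol) of 1-methoxy-3-methyl-1-(trimethylsilyloxy)buta-1,3-diene to but-2-ynal should give methyl (2E,5R)-5-hydroxy-3-methyloct-2-en-6-ynoate F1. This holds C1–OH, C2 and the (E)-C3=C4 alkene.
- TBSCl/imidazole gives methyl (2E,5R)-5-(tert-butyldimethylsilyloxy)-3-methyloct-2-en-6-ynoate F2.
- Cp2Zr(H)Cl adds syn across the alkyne with zirconium on the methyl-bearing carbon to give the alkenylzirconocene chloride F3 (not isolated). Iodine turns it into methyl (2E,5R,6E)-5-(tert-butyldimethylsilyloxy)-7-iodo-3-methylocta-2,6-dienoate F4.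
- i-Bu2AlH at −78 °C reduces the ester to (2E,5R,6E)-5-(tert-butyldimethylsilyloxy)-7-iodo-3-methylocta-2,6-dien-1-ol F5, and MnO2 oxidises it to (2E,5R,6E)-5-(tert-butyldimethylsilyloxy)-7-iodo-3-methylocta-2,6-dienal F6.
- Anti-selective allylboration with (E)-(4-methylpent-2-enyl)boronic acid pinacol ester under chiral phosphoric acid catalysis (chair transition state; catalyst controls the absolute sense) sets C5 and C6 together. It should give (3R,4R,5E,8R,9E)-8-(tert-butyldimethylsilyloxy)-10-iodo-6-methyl-3-(propan-2-yl)undeca-1,5,9-trien-4-ol F7.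
- TBSOTf/2,6-lutidine gives the bis(tert-butyldimethylsilyl) ether of the trienol F8.
- 9-BBN adds only to the terminal vinyl group to give the B-alkyl-9-borabicyclononane F9 (not isolated). An intramolecular B-alkyl Suzuki–Miyaura coupling (PdCl2(dppf), AsPh3, Cs2CO3, DMF/THF/H2O, high dilution) closes the ten-membered ring at C8–C9 with retention of the iodide geometry, giving the 1,5-bis(tert-butyldimethylsilyl) ether of the diene diol F10.
- Bu4NF buffered with AcOH in THF (no free alkoxide, so no anionic oxy-Cope rearrangement) frees diol 7.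

Step 6. What may go wrong: poor facial selectivity at one of the two alkenes (attack through the other rotamer), or acid-triggered transannular opening of the first-formed oxirane by the remaining alkene. Fallback: it sets out from diol 7 and comes back at diepoxy diol 8, and moves the stereocontrol from the substrate hydroxyls to a chiral catalyst. The epoxidation is run with Shi's fructose-derived ketone (the enantiomer matched to the S,S oxiranes; one enantiomer serves both alkenes, since they have the same substitution pattern) and 2KHSO5·KHSO4·K2SO4 (Oxone) in MeCN/dimethoxymethane/aqueous K2CO3 at pH 10.5 and 0 °C. The chiral dioxirane selects the exposed face it matches, and the basic medium excludes acid-induced cyclisation. This fallback makes no new compound (F0).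

Step 7. What may go wrong: poor site selectivity between the C1 and C5 hydroxyls, or Z-to-E isomerisation of the angeloyl group during the slow thermal acylation. Fallback: it sets out from diepoxy diol 8 and comes back at target 12, and separates the two hydroxyls by a protecting group instead of by acylation rate.
- Et3SiCl/imidazole in CH2Cl2 at −40 °C silylates the less hindered C1–OH to give the 1-O-triethylsilyl diepoxy diol F11.
- Ac2O/DMAP/pyridine acetylates C5–OH to give the 1-O-triethylsilyl 5-O-acetyl diepoxy diol F12.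
- Bu4NF/AcOH in THF at 0 °C removes the silyl group to give the 5-O-acetyl diepoxy diol F13.
- The single free hydroxyl of F13 is then esterified with mixed anhydride 10 (used in excess, at the lowest temperature that gives conversion) to give 12.

**Further compounds**

F1 | step 5 | methyl (2E,5R)-5-hydroxy-3-methyloct-2-en-6-ynoate | CC#C[C@H](O)C/C(C)=C/C(=O)OC
F2 | step 5 | methyl (2E,5R)-5-(tert-butyldimethylsilyloxy)-3-methyloct-2-en-6-ynoate | CC#C[C@H](O[Si](C)(C)C(C)(C)C)C/C(C)=C/C(=O)OC
F3 | step 5 | alkenylzirconocene chloride from F2 (zirconium on C7) | C/C(=C\[C@H](O[Si](C)(C)C(C)(C)C)C/C(C)=C/C(=O)OC)[Zr](Cl)(C1C=CC=C1)C1C=CC=C1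
F4 | step 5 | methyl (2E,5R,6E)-5-(tert-butyldimethylsilyloxy)-7-iodo-3-methylocta-2,6-dienoate | C/C(I)=C\[C@H](O[Si](C)(C)C(C)(C)C)C/C(C)=C/C(=O)OC
F5 | step 5 | (2E,5R,6E)-5-(tert-butyldimethylsilyloxy)-7-iodo-3-methylocta-2,6-dien-1-ol | C/C(I)=C\[C@H](O[Si](C)(C)C(C)(C)C)C/C(C)=C/CO
F6 | step 5 | (2E,5R,6E)-5-(tert-butyldimethylsilyloxy)-7-iodo-3-methylocta-2,6-dienal | C/C(I)=C\[C@H](O[Si](C)(C)C(C)(C)C)C/C(C)=C/C=O
F7 | step 5 | (3R,4R,5E,8R,9E)-8-(tert-butyldimethylsilyloxy)-10-iodo-6-methyl-3-(propan-2-yl)undeca-1,5,9-trien-4-ol | C/C(I)=C\[C@H](O[Si](C)(C)C(C)(C)C)C/C(C)=C/[C@H](O)[C@H](C(C)C)C=C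
F8 | step 5 | bis(tert-butyldimethylsilyl) ether of F7 | C/C(I)=C\[C@H](O[Si](C)(C)C(C)(C)C)C/C(C)=C/[C@H](O[Si](C)(C)C(C)(C)C)[C@H](C(C)C)C=C
F9 | step 5 | B-alkyl-9-borabicyclononane from F8 | C/C(I)=C\[C@H](O[Si](C)(C)C(C)(C)C)C/C(C)=C/[C@H](O[Si](C)(C)C(C)(C)C)[C@H](C(C)C)CCB1C2CCCC1CCC2
F10 | step 5 | 1,5-bis(tert-butyldimethylsilyl) ether of diol 7 | C1/C(C)=C/[C@H](O[Si](C)(C)C(C)(C)C)C/C(C)=C/[C@H](O[Si](C)(C)C(C)(C)C)[C@H](C(C)C)C1
F0 | step 6 | none | none
F11 | step 7 | 1-O-triethylsilyl ether of diepoxy diol 8 | CC[Si](CC)(CC)O[C@@H]1C[C@]2(C)O[C@H]2[C@H](O)[C@H](C(C)C)CC[C@]2(C)O[C@@H]12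
F12 | step 7 | 1-O-triethylsilyl 5-O-acetyl derivative of 8 | CC[Si](CC)(CC)O[C@@H]1C[C@]2(C)O[C@H]2[C@H](OC(C)=O)[C@H](C(C)C)CC[C@]2(C)O[C@@H]12
F13 | step 7 | 5-O-acetyl derivative of 8 (C1–OH free) | O[C@@H]1C[C@]2(C)O[C@H]2[C@H](OC(C)=O)[C@H](C(C)C)CC[C@]2(C)O[C@@H]12
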